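**Retrosynthetic overview**

- The feature used is in ring A: C4', the carbon bearing the pyran oxygen, is para to C1', the carbon bearing the chalcone carbonyl. The pyran ring (ring C) is therefore opened at its O–C4' bond to a 4'-fluoro chalcone with a (Z)-3-hydroxy-3-methylbut-1-enyl chain on C3'; its tertiary alkoxide closes the ring by intramolecular SNAr.
- The enone Cα=Cβ bond is cut by a Claisen–Schmidt disconnection into a ring A methyl ketone and a ring B aldehyde.
- Ring A ketone: 2-bromo-3-fluorophenol, then acetate, Fries rearrangement, MOM ether, Sonogashira coupling with 2-methylbut-3-yn-2-ol, and cis-semihydrogenation. Ring B aldehyde: ortho-C-prenylation of 4-hydroxybenzaldehyde, then MOM ether.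
- Rings A and B are bought as benzenes. Ring C is the only ring formed, in the penultimate step, and removal of both MOM groups ends the route.

Key step: step 9

Remark: primed locants (C1'–C6') denote ring A with C1' bearing the carbonyl; ring B is the prenylated ring. The target has no stereocentre, only the E enone. The aldol adduct of step 8 is racemic and its stereocentre is lost on dehydration.

**Route**

Step 1
Reactants: 1 2-bromo-3-fluorophenol
Product: 2 2-bromo-3-fluorophenyl acetate
Conditions: Ac2O, pyridine, DMAP (cat.), CH2Cl2, 0 °C to rt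
Reagents that add atoms: acetic anhydride, CC(=O)OC(C)=O
Why: O-acylation of the phenol under nucleophilic catalysis (esterification); no other group in 1 reacts.

Step 2
Reactants: 2 2-bromo-3-fluorophenyl acetate
Product: 3 1-(3-bromo-4-fluoro-2-hydroxyphenyl)ethanone
Conditions: AlCl3 (2 equiv), neat, 140 °C; then ice, aq. HCl
Reagents that add atoms: none
Why: Fries rearrangement, in which the acylium ion released by AlCl3 re-enters at the only free position ortho to oxygen, which is also para to fluorine, and the high temperature favours this chelated ortho product over the para isomer.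

Step 3
Reactants: 3 1-(3-bromo-4-fluoro-2-hydroxyphenyl)ethanone
Product: 4 1-[3-bromo-4-fluoro-2-(methoxymethoxy)phenyl]ethanone
Conditions: NaH (1.1 equiv), MOMCl, DMF, 0 °C to rt
Reagents that add atoms: chloromethyl methyl ether, COCCl
Why: MOM protection by O-alkylation of the sodium phenoxide with the α-chloro ether; one equivalent of NaH removes only the phenolic proton, which is far more acidic than the methyl ketone, and breaks the hydrogen bond to the carbonyl.

Step 4
Reactants: 4 1-[3-bromo-4-fluoro-2-(methoxymethoxy)phenyl]ethanone; 5 2-methylbut-3-yn-2-ol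
Product: 6 1-[4-fluoro-3-(3-hydroxy-3-methylbut-1-ynyl)-2-(methoxymethoxy)phenyl]ethanone
Conditions: PdCl2(PPh3)2 (cat.), CuI (cat.), Et3N, DMF, 80 °C
Reagents that add atoms: none
Why: Sonogashira coupling, in which zerovalent palladium inserts into the C–Br bond and leaves C–F alone, the alkynyl group is transferred from copper, and reductive elimination follows; the capped phenol cannot cyclise onto the alkyne to a benzofuran.

Step 5
Reactants: 6 1-[4-fluoro-3-(3-hydroxy-3-methylbut-1-ynyl)-2-(methoxymethoxy)phenyl]ethanone
Product: 7 1-[4-fluoro-3-[(Z)-3-hydroxy-3-methylbut-1-enyl]-2-(methoxymethoxy)phenyl]ethanone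
Conditions: H2 (1 atm), Pd/CaCO3 poisoned with Pb(OAc)2, quinoline, EtOAc, rt
Reagents that add atoms: none
Why: Lindlar semihydrogenation, in which syn delivery of hydrogen on the lead-poisoned palladium surface gives the Z alkene and stops at the alkene stage; the ketone, the C–F bond and the acetal are inert.

Step 6
Reactants: 8 4-hydroxybenzaldehyde; 9 1-bromo-3-methylbut-2-ene
Product: 10 4-hydroxy-3-(3-methylbut-2-enyl)benzaldehyde
Conditions: KOH (aq.), rt; then acidify, chromatography
Reagents that add atoms: none
Why: ortho-C-allylation of a phenoxide in water, where solvation of oxygen shifts the ambident anion toward carbon; the para position is blocked by the formyl group, and the neutral O-prenyl ether by-product is separated from the phenolic product by base extraction.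

Step 7
Reactants: 10 4-hydroxy-3-(3-methylbut-2-enyl)benzaldehyde
Product: 11 4-(methoxymethoxy)-3-(3-methylbut-2-enyl)benzaldehyde
Conditions: MOMCl, i-Pr2NEt, CH2Cl2, 0 °C to rt
Reagents that add atoms: chloromethyl methyl ether, COCCl
Why: MOM protection by O-alkylation of the phenol with the α-chloro ether under amine base; the aldehyde and the prenyl group are untouched.

Step 8
Reactants: 7 1-[4-fluoro-3-[(Z)-3-hydroxy-3-methylbut-1-enyl]-2-(methoxymethoxy)phenyl]ethanone; 11 4-(methoxymethoxy)-3-(3-methylbut-2-enyl)benzaldehyde
Product: 13 (E)-1-[4-fluoro-3-[(Z)-3-hydroxy-3-methylbut-1-enyl]-2-(methoxymethoxy)phenyl]-3-[4-(methoxymethoxy)-3-(3-methylbut-2-enyl)phenyl]prop-2-en-1-one, via β-hydroxy ketone 12 (not isolated)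
Conditions: KOH, EtOH/H2O, 0 °C to rt
Reagents that add atoms: none
Why: Claisen–Schmidt condensation, in which the methyl ketone enolate adds to the non-enolisable aldehyde and E1cB loss of water gives the thermodynamically preferred E enone; in the hydroxylic medium the tertiary alcohol stays largely protonated and the partly enolised ketone activates C4' poorly, so the fluorine should be kept.

Step 9
Reactants: 13 (E)-1-[4-fluoro-3-[(Z)-3-hydroxy-3-methylbut-1-enyl]-2-(methoxymethoxy)phenyl]-3-[4-(methoxymethoxy)-3-(3-methylbut-2-enyl)phenyl]prop-2-en-1-one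
Product: 14 (E)-1-[5-(methoxymethoxy)-2,2-dimethyl-2H-chromen-6-yl]-3-[4-(methoxymethoxy)-3-(3-methylbut-2-enyl)phenyl]prop-2-en-1-one (paratocarpin B bis(methoxymethyl) ether)
Conditions: KOt-Bu (1.2 equiv), THF/DMF, 0 °C to rt
Reagents that add atoms: none
Why: KOt-Bu deprotonates the tertiary alcohol, the alkoxide adds to C4' to give a Meisenheimer anion whose charge is carried onto the oxygen of the para carbonyl on C1', and loss of fluoride restores the arene; this is an intramolecular SNAr etherification, the known reaction of alkoxides with fluoroarenes activated by a para acyl group. Ring C closes in a six-membered mode by attack of oxygen on an aromatic sp2 carbon (6-exo with respect to the C4'–C5' π bond), and the Z alkene, twisted out of the arene plane by its two ortho neighbours, holds the alkoxide above C4'. No stereocentre is formed; the Z alkene becomes the C3=C4 bond of the chromene and the E enone is not touched. The selectivity needed is attack at C4' and not at C2', the other ortho carbon within reach of the alkoxide and itself ortho to the carbonyl; it should be secured because fluorine accelerates the addition step far more than the methoxymethoxy group does, and C2' is a more crowded, donor-substituted carbon. The chalcone has no enolisable hydrogen, so the base cannot convert the activating ketone into an enolate, and both phenols are capped, so no phenoxide pushes electrons into ring A; addition to the carbonyl carbon would need an eight-membered ring and the enone β-carbon is out of reach.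

Step 10
Reactants: 14 paratocarpin B bis(methoxymethyl) ether
Product: 15 paratocarpin B, (E)-1-(5-hydroxy-2,2-dimethyl-2H-chromen-6-yl)-3-[4-hydroxy-3-(3-methylbut-2-enyl)phenyl]prop-2-en-1-one
Conditions: 3 M aq. HCl, MeOH, rt
Reagents that add atoms: none
Why: acid-catalysed acetal cleavage (MOM removal) through oxocarbenium ions trapped by methanol; the MOM group ortho to the carbonyl leaves first, and at this acidity and temperature the prenyl group, the chromene double bond and the 2'-hydroxychalcone (flavanone closure) should not react.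

**Compound list**

1 | 2-bromo-3-fluorophenol | Oc1cccc(F)c1Br | starting material
2 | 2-bromo-3-fluorophenyl acetate | CC(=O)Oc1cccc(F)c1Br | intermediate
3 | 1-(3-bromo-4-fluoro-2-hydroxyphenyl)ethanone | CC(=O)c1ccc(F)c(Br)c1O | intermediate
4 | 1-[3-bromo-4-fluoro-2-(methoxymethoxy)phenyl]ethanone | CC(=O)c1ccc(F)c(Br)c1OCOC | intermediate
5 | 2-methylbut-3-yn-2-ol | CC(C)(O)C#C | starting material
6 | 1-[4-fluoro-3-(3-hydroxy-3-methylbut-1-ynyl)-2-(methoxymethoxy)phenyl]ethanone | CC(=O)c1ccc(F)c(C#CC(C)(C)O)c1OCOC | intermediate
7 | 1-[4-fluoro-3-[(Z)-3-hydroxy-3-methylbut-1-enyl]-2-(methoxymethoxy)phenyl]ethanone | CC(=O)c1ccc(F)c(/C=C\C(C)(C)O)c1OCOC | intermediate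
8 | 4-hydroxybenzaldehyde | O=Cc1ccc(O)cc1 | starting material
9 | 1-bromo-3-methylbut-2-ene | CC(C)=CCBr | starting material
10 | 4-hydroxy-3-(3-methylbut-2-enyl)benzaldehyde | CC(C)=CCc1cc(C=O)ccc1O | intermediate
11 | 4-(methoxymethoxy)-3-(3-methylbut-2-enyl)benzaldehyde | CC(C)=CCc1cc(C=O)ccc1OCOC | intermediate
12 | 1-[4-fluoro-3-[(Z)-3-hydroxy-3-methylbut-1-enyl]-2-(methoxymethoxy)phenyl]-3-hydroxy-3-[4-(methoxymethoxy)-3-(3-methylbut-2-enyl)phenyl]propan-1-one (racemic aldol adduct, not isolated) | CC(C)=CCc1cc(C(O)CC(=O)c2ccc(F)c(/C=C\C(C)(C)O)c2OCOC)ccc1OCOC | intermediate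
13 | (E)-1-[4-fluoro-3-[(Z)-3-hydroxy-3-methylbut-1-enyl]-2-(methoxymethoxy)phenyl]-3-[4-(methoxymethoxy)-3-(3-methylbut-2-enyl)phenyl]prop-2-en-1-one | CC(C)=CCc1cc(/C=C/C(=O)c2ccc(F)c(/C=C\C(C)(C)O)c2OCOC)ccc1OCOC | intermediate
14 | (E)-1-[5-(methoxymethoxy)-2,2-dimethyl-2H-chromen-6-yl]-3-[4-(methoxymethoxy)-3-(3-methylbut-2-enyl)phenyl]prop-2-en-1-one | CC(C)=CCc1cc(/C=C/C(=O)c2ccc3c(c2OCOC)C=CC(C)(C)O3)ccc1OCOC | intermediate
15 | paratocarpin B | CC(C)=CCc1cc(/C=C/C(=O)c2ccc3c(c2O)C=CC(C)(C)O3)ccc1O | target

**Count**

Total steps: 10. Longest linear sequence: 8 steps (steps 1, 2, 3, 4, 5, 8, 9, 10).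

**Steps most likely to fail**

Step 9. Displacement of fluoride may be outrun by addition of alkoxide to the enone, by base-induced cleavage of the chalcone, or by attack at C2' with loss of the methoxymethoxy group, if the carbonyl, twisted by its ortho substituent, activates C4' less than expected. The fallback builds the pyran ring before the chalcone by known chromenylation. It sets out from aldehyde 11 as the ring B partner. Commercial 2,4-dihydroxyacetophenone is heated with 3-methylbut-2-enal in pyridine; condensation at the carbon between the two hydroxyl groups and oxa-6π electrocyclisation onto the non-chelated hydroxyl should give 1-(5-hydroxy-2,2-dimethyl-2H-chromen-6-yl)ethanone F1. NaH and MOMCl in DMF convert it into 1-[5-(methoxymethoxy)-2,2-dimethyl-2H-chromen-6-yl]ethanone F2. Claisen–Schmidt condensation of F2 with 11 (KOH, EtOH/H2O) passes through the racemic β-hydroxy ketone 3-hydroxy-1-[5-(methoxymethoxy)-2,2-dimethyl-2H-chromen-6-yl]-3-[4-(methoxymethoxy)-3-(3-methylbut-2-enyl)phenyl]propan-1-one F3 and comes back to the route at 14.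

Step 8. During the slow condensation of the electron-rich aldehyde, fluoride may be displaced early, either by the side-chain alkoxide or by ethoxide from the medium. The fallback moves the condensation ahead of the semihydrogenation, where the linear alkyne cannot reach C4'. It sets out from alkynyl ketone 6 and aldehyde 11. Under KOH in EtOH/H2O they should condense through the racemic aldol adduct 1-[4-fluoro-3-(3-hydroxy-3-methylbut-1-ynyl)-2-(methoxymethoxy)phenyl]-3-hydroxy-3-[4-(methoxymethoxy)-3-(3-methylbut-2-enyl)phenyl]propan-1-one F4 to (E)-1-[4-fluoro-3-(3-hydroxy-3-methylbut-1-ynyl)-2-(methoxymethoxy)phenyl]-3-[4-(methoxymethoxy)-3-(3-methylbut-2-enyl)phenyl]prop-2-en-1-one F5. Hydrogenation of F5 over Pd/CaCO3 poisoned with Pb(OAc)2 in the presence of quinoline, stopped after one equivalent of H2, is expected to reduce the alkyne in preference to the enone and the trisubstituted alkene, and comes back to the route at 13.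

Step 2. The acyl group may migrate to the position para to oxygen, or AlCl3 at high temperature may shift or remove the bromine. The fallback introduces the carbonyl carbon by ortho-selective formylation and sets out from phenol 1. MgCl2, Et3N and paraformaldehyde in MeCN at reflux formylate only the free ortho position and should give 3-bromo-4-fluoro-2-hydroxybenzaldehyde F6. NaH and MOMCl give 3-bromo-4-fluoro-2-(methoxymethoxy)benzaldehyde F7. MeMgBr in THF at −78 °C adds to the aldehyde to give racemic 1-[3-bromo-4-fluoro-2-(methoxymethoxy)phenyl]ethanol F8. Oxidation of F8 with Dess–Martin periodinane in CH2Cl2 comes back to the route at ketone 4.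

**Further compounds**

F1 | step 9 | 1-(5-hydroxy-2,2-dimethyl-2H-chromen-6-yl)ethanone | CC(=O)c1ccc2c(c1O)C=CC(C)(C)O2
F2 | step 9 | 1-[5-(methoxymethoxy)-2,2-dimethyl-2H-chromen-6-yl]ethanone | CC(=O)c1ccc2c(c1OCOC)C=CC(C)(C)O2
F3 | step 9 | 3-hydroxy-1-[5-(methoxymethoxy)-2,2-dimethyl-2H-chromen-6-yl]-3-[4-(methoxymethoxy)-3-(3-methylbut-2-enyl)phenyl]propan-1-one (racemic) | CC(C)=CCc1cc(C(O)CC(=O)c2ccc3c(c2OCOC)C=CC(C)(C)O3)ccc1OCOC
F4 | step 8 | 1-[4-fluoro-3-(3-hydroxy-3-methylbut-1-ynyl)-2-(methoxymethoxy)phenyl]-3-hydroxy-3-[4-(methoxymethoxy)-3-(3-methylbut-2-enyl)phenyl]propan-1-one (racemic) | CC(C)=CCc1cc(C(O)CC(=O)c2ccc(F)c(C#CC(C)(C)O)c2OCOC)ccc1OCOC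
F5 | step 8 | (E)-1-[4-fluoro-3-(3-hydroxy-3-methylbut-1-ynyl)-2-(methoxymethoxy)phenyl]-3-[4-(methoxymethoxy)-3-(3-methylbut-2-enyl)phenyl]prop-2-en-1-one | CC(C)=CCc1cc(/C=C/C(=O)c2ccc(F)c(C#CC(C)(C)O)c2OCOC)ccc1OCOC
F6 | step 2 | 3-bromo-4-fluoro-2-hydroxybenzaldehyde | O=Cc1ccc(F)c(Br)c1O
F7 | step 2 | 3-bromo-4-fluoro-2-(methoxymethoxy)benzaldehyde | O=Cc1ccc(F)c(Br)c1OCOC
F8 | step 2 | 1-[3-bromo-4-fluoro-2-(methoxymethoxy)phenyl]ethanol (racemic) | CC(O)c1ccc(F)c(Br)c1OCOC
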